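## The problem

Isodihydromaldoxin (20) is a diaryl ether. Ring A is a 3,5-dioxygenated methyl benzoate (A1 CO2Me, A2 ether carbon, A3 OMe, A5 OH). Ring B is a fully substituted salicylic acid (B1 CO2H, B2 OH, B3 Cl, B4 CH3, B6 ether carbon). The ether oxygen has three ortho neighbours (ester and methoxy on ring A, carboxyl on ring B), so a late C–O coupling of two finished arenes would be slow and would need extra activating groups. There is no stereocentre, so nothing has to be relayed; the task is one of position and of protection state. Two carboxyls must end as a free acid (ring B) and a methyl ester (ring A), three phenolic oxygens must end as OH (B2, A5) and OMe (A3), and the chlorine must sit between the B2 oxygen and the methyl group, a position that electrophilic chlorination of a 3-alkoxyphenol does not reliably reach. The methyl ester rules out hydroxide late in the route, the aryl chloride rules out hydrogenolysis, and the 2,6-dioxygenated benzoic acid decarboxylates easily and is best released last. The enabling feature lies in ring A: A3 and A5 carry oxygen in a 1,3 relationship, so the ring is the enol form of a cyclohexene-1,3-dione, and A2 lies between the carbonyl-derived A3 and the ester-bearing A1. A2–A3 can therefore come from an aryloxy-substituted two-carbon acid unit already attached to the ring B oxygen, and A4–A5–A6–A1 from an acetyl-substituted ynoate, so that the hindered ether bond is made as a simple phenol O-alkylation.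

## Retrosynthesis

20 ⇒ 19. No skeletal bond is cut. The ring B acid and the B2 hydroxyl are carried as a tert-butyl ester and a methyl ether. Both hang on the same carbonyl, so BCl3 can remove them in one operation, while the A3 methyl ether (no carbonyl neighbour) and the methyl ester stay. A free salicylic acid carried earlier would risk decarboxylation and would be methylated in step 9; a benzyl ester would need hydrogenolysis next to the C–Cl bond.

19 ⇒ 16 (through 18 and 17). The A3 O–CH3 bond is cut. Resorcinol 16 has two hydroxyls that differ only in their surroundings: A5 has two ortho hydrogens, A3 lies next to the aryloxy group. A bulky silyl group on A5, methylation of A3 and desilylation are the price for building ring A as a resorcinol.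

16 ⇒ 8 + 13 (key disconnection). Bonds A2–A1 and A4–A3 are cut. The forward reaction is a Michael addition of the aryloxymalonate 8 to ynone 13, giving 14, followed by Claisen closure to dione 15 and loss of the spare ester as dimethyl carbonate. Cutting the aryl–oxygen bond instead would require coupling at a tri-ortho-substituted ether. An alkene acceptor instead of the alkyne would aromatise only by expelling the aryloxide. A plain aryloxyacetate would need a lithium amide, and its hard enolate could add to the ketone of 13, deprotonate the acetyl group or close onto the ring B ester. The second ester makes the donor a soft, stabilised carbanion that is generated with carbonate, and it is removed in the aromatisation. Both precursors are simple: 8 carries all of ring B, 13 has six carbons.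

8 ⇒ 6 + 7. The O–C(sp3) bond is cut: alkylation of the salicylate phenol 6 with dimethyl chloromalonate (7). The forward reaction needs only that the chelated phenoxide is nucleophilic enough and that the tert-butyl ester resists the malonate anion.

6 ⇒ 5 ⇒ 3 + 4. The B1–carboxyl bond is cut. The carboxyl is delivered intramolecularly from the phenol oxygen: carbonate 5 (from phenol 3 and di-tert-butyl dicarbonate 4) is lithiated at the one position flanked by two oxygen groups and rearranges to the tert-butyl salicylate 6. This places the ester between the two oxygens and gives directly the ester type that step 11 can cleave.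

3 ⇒ 1. The phenolic C–O bond at B6 is cut. Sterically controlled C–H borylation of 2-chloro-3-methylanisole (1) and oxidation of boronate 2 put the hydroxyl para to the chlorine with no ambiguity. Introducing chlorine by electrophilic substitution of a chlorine-free 3-alkoxyphenol was rejected: the position ortho to the hydroxyl and para to the alkoxy group competes with, and probably beats, the one needed.

13 ⇒ 12 ⇒ 9 + 10. The C3–C4 bond of the ynone is cut: the lithium acetylide 11 of methyl propiolate (9) adds to acetaldehyde (10), and the propargylic alcohol 12 is oxidised.

## Roads not taken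

Alternative 1: The O–B6 bond and the B1–carboxyl bond are cut together. Fluoride (CsF) would release from silyl triflate A2 the aryne spanning B1 and B6. The phenoxide of bromophenol A3 would add at B6, the aryne carbon remote from the methoxy group, and the aryl anion left at B1 would be trapped by carbon dioxide to give acid A1.
- Merits: two finished arenes are joined in one step with the regiochemistry set by the 3-alkoxyaryne. The A3 methyl ether and a masked A5 hydroxyl come in with A3, so the differentiation that costs the chosen plan steps 8–10 does not arise. The ring B acid is born free. On convergence and on the hydroxyl problem this road is the better one.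
- Weak points: the nucleophile is a 2,6-disubstituted phenoxide. The B1 anion lies close to the ring A bromine, so protonation or bromine transfer can outrun capture of CO2. The bromide must then be carbonylated to the methyl ester beside a free, hindered acid, and MOM removal and B2 demethylation follow. A2 needs three to four steps from phenol 3.
- Comparison: the overall length is similar. The chosen plan offers in return a ring-forming step whose side paths are reversible and drain to the arene, and reagents that are stable and cheap.

Alternative 2: Ring A is cut through A2–A3 and A1–A6 at a non-aromatic level. The (Z)-alkylidene benzofuranone A5 and diene A6 would combine in a Diels–Alder reaction to the spiro enone A4. Dehydrogenation to dienone A7 and hydroxide attack on the benzofuranone carbonyl (retro-Claisen) would then release ring A as a phenol and ring B as the free acid.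
- Merits: the A3 oxygen enters as a methyl enol ether and the A5 oxygen as a ketone, and the ring opening delivers the ring B acid beside the ring A ester. Both differentiation problems of the chosen plan are solved by construction, and in this respect the road is superior.
- Weak points: A4 is one oxidation level short of an arene, hence the extra step to A7. The dienophile has two acceptor groups pulling in opposite directions, and the cycloaddition must build a quaternary spiro centre. The opening must select the hindered ketone over the methyl ester and the vinylogous ester. A5 needs about four steps from salicylate 6. Two stereocentres and a ring are made only to be destroyed, and B2 demethylation remains.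
- Comparison: the chosen plan forms ring A directly at the arene level in one flask, with no redox correction and no cycloaddition regiochemistry to control.

Alternative 3: Ring B is cut through B6–B1 and B5–B4. The aryl ethynyl ether A9 would add across C3 and C6 of pyrone A10, and loss of CO2 from the bridged lactone would give the diaryl ether A8.
- Merits: the fully substituted ring B arises with defined regiochemistry (the nucleophilic alkyne terminus bonds to C6 of the 3-carboxylated pyrone). Ring A carries its final A3 methyl ether. One acid treatment of A8 would remove both MOM groups and the tert-butyl ester, so the endgame is a single step against four in the chosen plan.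
- Weak points: the burden moves to the fragments. An ethynyl ether of a hindered, ester-bearing phenol is made through a dichlorovinyl ether and strong base, which the methyl ester does not tolerate well, and it is sensitive to hydration. A10 needs a chlorine at C5, where the pyrone does not react readily with electrophiles. The cycloaddition needs heat close to the limit of the tert-butyl ester.
- Comparison: the chosen plan has the longer endgame but uses fragments that are each available in four steps or fewer by standard reactions.

Key step: step 7

Remark: 2-chloro-3-methylanisole (1) is taken to be purchasable as such.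

Step 1
Reactants: 1 2-chloro-3-methylanisole (2-chloro-1-methoxy-3-methylbenzene)
Product: 3 4-chloro-3-methoxy-5-methylphenol, via aryl boronate 2 (not isolated)
Conditions: [Ir(OMe)(cod)]2 (1.5 mol%), 4,4'-di-tert-butyl-2,2'-bipyridine (3 mol%), B2pin2, THF, 80 °C; then KHSO5 (as Oxone), acetone–H2O, rt
Reagents that add atoms: bis(pinacolato)diboron, CC1(C)OB(OC1(C)C)B1OC(C)(C)C(C)(C)O1 (boron carried only as far as 2); potassium peroxymonosulfate, [K+].[O-]S(=O)(=O)OO
Why: Iridium-catalysed aromatic C–H borylation is sterically controlled and takes the only ring hydrogen of 1 without an ortho substituent (meta to OMe and CH3, para to Cl); oxidation of the C–B bond with retention gives the phenol, so the chlorine ends para to the hydroxyl without any electrophilic chlorination.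

Step 2
Reactants: 3 4-chloro-3-methoxy-5-methylphenol; 4 di-tert-butyl dicarbonate
Product: 5 tert-butyl (4-chloro-3-methoxy-5-methylphenyl) carbonate
Conditions: DMAP (5 mol%), MeCN, rt
Reagents that add atoms: none
Why: DMAP-catalysed acyl transfer converts the unhindered phenol into its tert-butyl carbonate, which serves as directing group and carboxyl source in step 3.

Step 3
Reactants: 5 tert-butyl (4-chloro-3-methoxy-5-methylphenyl) carbonate
Product: 6 tert-butyl 3-chloro-6-hydroxy-2-methoxy-4-methylbenzoate
Conditions: LiN(iPr)2 (1.5 equiv), THF, −78 → −20 °C; aq. NH4Cl
Reagents that add atoms: none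
Why: Anionic ortho-Fries rearrangement: lithium diisopropylamide removes the hydrogen flanked by the carbonate and the methoxy group (the only site activated by two directing groups) and the aryllithium takes the tert-butoxycarbonyl group from oxygen in a 1,3 O-to-C shift; the chlorine has no ortho hydrogen, so no aryne can form.

Step 4
Reactants: 6 tert-butyl 3-chloro-6-hydroxy-2-methoxy-4-methylbenzoate; 7 dimethyl 2-chloropropanedioate (dimethyl chloromalonate)
Product: 8 dimethyl 2-[2-(tert-butoxycarbonyl)-4-chloro-3-methoxy-5-methylphenoxy]propanedioate
Conditions: K2CO3, DMF, rt → 40 °C; dil. HCl work-up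
Reagents that add atoms: none
Why: Williamson-type SN2 O-alkylation of the potassium phenoxide of 6 by the doubly activated secondary chloride; the chloride is preferred to the bromide because it is a poorer halogen donor, and the hindered tert-butyl ester is not attacked productively by the malonate anion of the product.

Step 5
Reactants: 9 methyl propiolate; 10 acetaldehyde
Product: 12 methyl 4-hydroxypent-2-ynoate (racemic), via lithium acetylide 11 (not isolated)
Conditions: LiN(SiMe3)2, THF, −78 °C; then MeCHO, −78 °C; aq. NH4Cl
Reagents that add atoms: none
Why: Deprotonation of the acidic alkyne C–H at −78 °C gives the acetylide without attack on the ester, and its 1,2-addition to the aldehyde gives the propargylic alcohol; the new stereocentre is racemic and is removed by the oxidation in step 6.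

Step 6
Reactants: 12 methyl 4-hydroxypent-2-ynoate (racemic)
Product: 13 methyl 4-oxopent-2-ynoate
Conditions: Dess–Martin periodinane, CH2Cl2, 0 °C → rt
Reagents that add atoms: none
Why: Dess–Martin oxidation of a secondary propargylic alcohol under near-neutral, non-aqueous conditions that the base- and nucleophile-sensitive ynone tolerates; 13 is used at once.

Step 7
Reactants: 8 dimethyl 2-[2-(tert-butoxycarbonyl)-4-chloro-3-methoxy-5-methylphenoxy]propanedioate; 13 methyl 4-oxopent-2-ynoate
Product: 16 tert-butyl 3-chloro-6-[2,4-dihydroxy-6-(methoxycarbonyl)phenoxy]-2-methoxy-4-methylbenzoate, via Michael adduct 14 (not isolated), via cyclohexenedione 15 (not isolated)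
Conditions: Cs2CO3 (0.2 equiv), MeCN, 0 °C; then NaOMe (3 equiv), MeOH, 0 → 45 °C; aq. HCl
Reagents that add atoms: none
Why: Caesium carbonate generates a small concentration of the soft malonate carbanion of 8, which adds to the alkyne carbon of 13 that bears the ester (β to the ketone), and the allenolate is protonated by further 8, so that the Michael adduct 14 accumulates (A2–A1 bond). Sodium methoxide then forms the methyl ketone enolate of 14, which attacks one of the two geminal esters in a 6-exo-trig (enolexo) Claisen condensation and closes ring A as dione 15 (A4–A3 bond). Methoxide next attacks the remaining ester on the quaternary A2 of 15 (retro-Claisen), releasing dimethyl carbonate and the aromatic resorcinolate, the thermodynamic sink of the reversible species in the flask; acid then gives 16. The closest known reaction type is the Michael–Claisen annulation of malonates with conjugated ynones or β-alkoxy enones to resorcylates (the dimedone annulation at the alkyne oxidation level), joined to the familiar alkoxide cleavage of non-enolisable β-keto esters. The step needs attack β to the ketone and not β to the ester: the ketone is the stronger activating group, and the wrong adduct could close only a five-membered ring and can revert by methoxide addition–elimination. The geometry of 14 (A2 cis to the acetyl group for closure) need not be set, since reversible methoxide addition interconverts the alkene isomers. No stereocentre survives: the quaternary A2 of 15 is racemic and becomes an arene carbon. The malonate anion cannot close productively onto the tert-butyl ester of ring B (a hindered, non-enolisable β-keto ester would result), and at the alkyne oxidation level the aryloxy group stays on A2, whereas an alkene acceptor would aromatise only by expelling it.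

Step 8
Reactants: 16 tert-butyl 3-chloro-6-[2,4-dihydroxy-6-(methoxycarbonyl)phenoxy]-2-methoxy-4-methylbenzoate
Product: 17 tert-butyl 3-chloro-6-[2-hydroxy-6-(methoxycarbonyl)-4-(triisopropylsilyloxy)phenoxy]-2-methoxy-4-methylbenzoate
Conditions: iPr3SiCl (1.05 equiv), imidazole, DMF, 0 °C
Reagents that add atoms: triisopropylsilyl chloride, CC(C)[Si](Cl)(C(C)C)C(C)C
Why: Sterically controlled silylation: the A5 hydroxyl has two ortho hydrogens while the A3 hydroxyl is ortho to the bulky aryloxy group, so one equivalent of the large silyl chloride at 0 °C should take A5 only.

Step 9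
Reactants: 17 tert-butyl 3-chloro-6-[2-hydroxy-6-(methoxycarbonyl)-4-(triisopropylsilyloxy)phenoxy]-2-methoxy-4-methylbenzoate
Product: 18 tert-butyl 3-chloro-2-methoxy-6-[2-methoxy-6-(methoxycarbonyl)-4-(triisopropylsilyloxy)phenoxy]-4-methylbenzoate
Conditions: MeI, K2CO3, acetone, 40 °C
Reagents that add atoms: iodomethane, CI
Why: Williamson O-methylation of the one remaining phenol (A3); the triisopropylsilyl aryl ether and both esters are stable to K2CO3 in acetone.

Step 10
Reactants: 18 tert-butyl 3-chloro-2-methoxy-6-[2-methoxy-6-(methoxycarbonyl)-4-(triisopropylsilyloxy)phenoxy]-4-methylbenzoate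
Product: 19 tert-butyl 3-chloro-6-[4-hydroxy-2-methoxy-6-(methoxycarbonyl)phenoxy]-2-methoxy-4-methylbenzoate
Conditions: Bu4NF, AcOH, THF, 0 °C
Reagents that add atoms: none
Why: Fluoride-induced Si–O cleavage; the acetic acid buffer keeps the medium from becoming basic enough to touch the methyl ester.

Step 11
Reactants: 19 tert-butyl 3-chloro-6-[4-hydroxy-2-methoxy-6-(methoxycarbonyl)phenoxy]-2-methoxy-4-methylbenzoate
Product: 20 isodihydromaldoxin, 3-chloro-2-hydroxy-6-[4-hydroxy-2-methoxy-6-(methoxycarbonyl)phenoxy]-4-methylbenzoic acid
Conditions: BCl3 (excess), CH2Cl2, −78 → 0 °C; then H2O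
Reagents that add atoms: none
Why: Lewis-acid dealkylation: BCl3 ionises the tert-butyl ester and, chelated between the resulting carboxyl and the B2 oxygen, removes the one methyl ether that is ortho to a carbonyl; the A3 methyl ether has no carbonyl neighbour and the methyl ester is inert at 0 °C.

## Compound list

1 | 2-chloro-3-methylanisole (2-chloro-1-methoxy-3-methylbenzene) | COc1cccc(C)c1Cl | starting material
2 | 2-(4-chloro-3-methoxy-5-methylphenyl)-4,4,5,5-tetramethyl-1,3,2-dioxaborolane | COc1cc(cc(C)c1Cl)B1OC(C)(C)C(C)(C)O1 | intermediate
3 | 4-chloro-3-methoxy-5-methylphenol | COc1cc(O)cc(C)c1Cl | intermediate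
4 | di-tert-butyl dicarbonate | CC(C)(C)OC(=O)OC(=O)OC(C)(C)C | starting material
5 | tert-butyl (4-chloro-3-methoxy-5-methylphenyl) carbonate | COc1cc(OC(=O)OC(C)(C)C)cc(C)c1Cl | intermediate
6 | tert-butyl 3-chloro-6-hydroxy-2-methoxy-4-methylbenzoate | COc1c(Cl)c(C)cc(O)c1C(=O)OC(C)(C)C | intermediate
7 | dimethyl 2-chloropropanedioate | COC(=O)C(Cl)C(=O)OC | starting material
8 | dimethyl 2-[2-(tert-butoxycarbonyl)-4-chloro-3-methoxy-5-methylphenoxy]propanedioate | COC(=O)C(Oc1cc(C)c(Cl)c(OC)c1C(=O)OC(C)(C)C)C(=O)OC | intermediate
9 | methyl propiolate | C#CC(=O)OC | starting material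
10 | acetaldehyde | CC=O | starting material
11 | methyl 3-lithioprop-2-ynoate | [Li]C#CC(=O)OC | intermediate
12 | methyl 4-hydroxypent-2-ynoate (racemic) | CC(O)C#CC(=O)OC | intermediate
13 | methyl 4-oxopent-2-ynoate | COC(=O)C#CC(C)=O | intermediate
14 | trimethyl (2E)-1-[2-(tert-butoxycarbonyl)-4-chloro-3-methoxy-5-methylphenoxy]-4-oxopent-2-ene-1,1,2-tricarboxylate | COC(=O)C(Oc1cc(C)c(Cl)c(OC)c1C(=O)OC(C)(C)C)(C(=O)OC)/C(C(=O)OC)=C\C(C)=O | intermediate
15 | dimethyl 1-[2-(tert-butoxycarbonyl)-4-chloro-3-methoxy-5-methylphenoxy]-4,6-dioxocyclohex-2-ene-1,2-dicarboxylate (racemic) | COC(=O)C1=CC(=O)CC(=O)C1(Oc2cc(C)c(Cl)c(OC)c2C(=O)OC(C)(C)C)C(=O)OC | intermediate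
16 | tert-butyl 3-chloro-6-[2,4-dihydroxy-6-(methoxycarbonyl)phenoxy]-2-methoxy-4-methylbenzoate | COC(=O)c1cc(O)cc(O)c1Oc1cc(C)c(Cl)c(OC)c1C(=O)OC(C)(C)C | intermediate
17 | tert-butyl 3-chloro-6-[2-hydroxy-6-(methoxycarbonyl)-4-(triisopropylsilyloxy)phenoxy]-2-methoxy-4-methylbenzoate | COC(=O)c1cc(O[Si](C(C)C)(C(C)C)C(C)C)cc(O)c1Oc1cc(C)c(Cl)c(OC)c1C(=O)OC(C)(C)C | intermediate
18 | tert-butyl 3-chloro-2-methoxy-6-[2-methoxy-6-(methoxycarbonyl)-4-(triisopropylsilyloxy)phenoxy]-4-methylbenzoate | COC(=O)c1cc(O[Si](C(C)C)(C(C)C)C(C)C)cc(OC)c1Oc1cc(C)c(Cl)c(OC)c1C(=O)OC(C)(C)C | intermediate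
19 | tert-butyl 3-chloro-6-[4-hydroxy-2-methoxy-6-(methoxycarbonyl)phenoxy]-2-methoxy-4-methylbenzoate | COC(=O)c1cc(O)cc(OC)c1Oc1cc(C)c(Cl)c(OC)c1C(=O)OC(C)(C)C | intermediate
20 | isodihydromaldoxin, 3-chloro-2-hydroxy-6-[4-hydroxy-2-methoxy-6-(methoxycarbonyl)phenoxy]-4-methylbenzoic acid | COC(=O)c1cc(O)cc(OC)c1Oc1cc(C)c(Cl)c(O)c1C(=O)O | target

## Step count and least certain steps

Total: 11 steps. Longest linear sequence: 9 steps (1, 2, 3, 4, 7, 8, 9, 10, 11); steps 5 and 6 form the two-step branch to 13.

Step 7 (key step). The conjugate addition may be too slow for a tertiary carbanion that carries a bulky aryloxy group, so that base-induced oligomerisation of the ynone takes over. Alternatively the ring closure may stall because methoxide is diverted into reversible additions to the enone. The fallback sets out from phenol 6: alkylation with methyl bromoacetate (K2CO3, acetone) gives tert-butyl 3-chloro-2-methoxy-6-(2-methoxy-2-oxoethoxy)-4-methylbenzoate F1. Its lithium enolate (LiN(iPr)2, THF, −78 °C) is treated with 13 and then with NaOMe in MeOH. The secondary enolate is much less hindered, and the adduct aromatises by tautomerisation after the Claisen closure. The route is rejoined at 16. The price is a hard enolate that can add to the ketone or close onto the tert-butyl ester, which is why this is the reserve.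

Step 3. The amide base may attack the carbonate carbonyl, or the tert-butoxycarbonyl group may be transferred between molecules before the 1,3-shift, so that the carbonate is lost and not migrated. The fallback sets out from phenol 3 and rejoins at 6:
- MOMCl and iPr2NEt give 2-chloro-1-methoxy-5-(methoxymethoxy)-3-methylbenzene F2.
- Lithiation between the two oxygens (n-butyllithium, THF, 0 °C) and quenching with CO2 give 3-chloro-2-methoxy-6-(methoxymethoxy)-4-methylbenzoic acid F3.
- HCl in MeOH removes the acetal to give 3-chloro-6-hydroxy-2-methoxy-4-methylbenzoic acid F4.
- N,N-Dimethylformamide di-tert-butyl acetal (toluene, 80 °C) esterifies the carboxyl and returns 6.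

Step 4. Displacement at the secondary, doubly activated carbon by a chelated phenoxide may be slow, and the enolate of the product may then consume a second molecule of 7. The fallback sets out from 6 and uses a carbenoid O–H insertion in place of the substitution: dimethyl 2-diazopropanedioate F5 with Rh2(OAc)4 (1 mol%) in CH2Cl2 at 40 °C inserts into the phenol O–H bond under neutral conditions and returns 8.

Step 11. The tert-butyl cation set free beside BCl3 may alkylate the electron-rich ring A (A4 or A6), and warming may start cleavage of the A3 methyl ether. The fallback sets out from 19 and separates the two cleavages. Trifluoroacetic acid with triethylsilane in CH2Cl2 at 0 °C removes the tert-butyl group under cation-scavenging conditions and gives 3-chloro-6-[4-hydroxy-2-methoxy-6-(methoxycarbonyl)phenoxy]-2-methoxy-4-methylbenzoic acid F6. BCl3 at −78 °C, now chelated by the free acid, then removes only the B2 methyl group and gives 20.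

The selective silylation in step 8 is judged safer than these, because the two hydroxyls differ by a full ortho substituent.

## Further compounds

F1 | step 7 | tert-butyl 3-chloro-2-methoxy-6-(2-methoxy-2-oxoethoxy)-4-methylbenzoate | COC(=O)COc1cc(C)c(Cl)c(OC)c1C(=O)OC(C)(C)C
F2 | step 3 | 2-chloro-1-methoxy-5-(methoxymethoxy)-3-methylbenzene | COCOc1cc(C)c(Cl)c(OC)c1
F3 | step 3 | 3-chloro-2-methoxy-6-(methoxymethoxy)-4-methylbenzoic acid | COCOc1cc(C)c(Cl)c(OC)c1C(=O)O
F4 | step 3 | 3-chloro-6-hydroxy-2-methoxy-4-methylbenzoic acid | COc1c(Cl)c(C)cc(O)c1C(=O)O
F5 | step 4 | dimethyl 2-diazopropanedioate | COC(=O)C(=[N+]=[N-])C(=O)OC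
F6 | step 11 | 3-chloro-6-[4-hydroxy-2-methoxy-6-(methoxycarbonyl)phenoxy]-2-methoxy-4-methylbenzoic acid | COC(=O)c1cc(O)cc(OC)c1Oc1cc(C)c(Cl)c(OC)c1C(=O)O
A1 | alternative 1 | 2-[2-bromo-6-methoxy-4-(methoxymethoxy)phenoxy]-5-chloro-6-methoxy-4-methylbenzoic acid | COCOc1cc(Br)c(Oc2cc(C)c(Cl)c(OC)c2C(=O)O)c(OC)c1
A2 | alternative 1 | 4-chloro-3-methoxy-5-methyl-2-(trimethylsilyl)phenyl trifluoromethanesulfonate | COc1c(Cl)c(C)cc(OS(=O)(=O)C(F)(F)F)c1[Si](C)(C)C
A3 | alternative 1 | 2-bromo-6-methoxy-4-(methoxymethoxy)phenol | COCOc1cc(Br)c(O)c(OC)c1
A4 | alternative 2 | racemic methyl 5-chloro-2',4-dimethoxy-6-methyl-3,4'-dioxo-3H-spiro[benzofuran-2,1'-cyclohex-2'-ene]-6'-carboxylate, ester cis to the furanone oxygen (one enantiomer drawn) | COC(=O)[C@@H]1CC(=O)C=C(OC)[C@]12Oc3cc(C)c(Cl)c(OC)c3C2=O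
A5 | alternative 2 | methyl (2Z)-2-(5-chloro-4-methoxy-6-methyl-3-oxo-1-benzofuran-2(3H)-ylidene)acetate | COC(=O)/C=C1\Oc2cc(C)c(Cl)c(OC)c2C1=O
A6 | alternative 2 | 1,1-dimethoxy-3-(trimethylsilyloxy)buta-1,3-diene | COC(OC)=CC(=C)O[Si](C)(C)C
A7 | alternative 2 | racemic methyl 5-chloro-2',4-dimethoxy-6-methyl-3,4'-dioxo-3H-spiro[benzofuran-2,1'-cyclohexa-2',5'-diene]-6'-carboxylate | COC(=O)C1=CC(=O)C=C(OC)C12Oc3cc(C)c(Cl)c(OC)c3C2=O
A8 | alternative 3 | tert-butyl 3-chloro-6-[2-methoxy-6-(methoxycarbonyl)-4-(methoxymethoxy)phenoxy]-2-(methoxymethoxy)-4-methylbenzoate | COCOc1cc(OC)c(Oc2cc(C)c(Cl)c(OCOC)c2C(=O)OC(C)(C)C)c(c1)C(=O)OC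
A9 | alternative 3 | methyl 2-(ethynyloxy)-3-methoxy-5-(methoxymethoxy)benzoate | COCOc1cc(OC)c(OC#C)c(c1)C(=O)OC
A10 | alternative 3 | tert-butyl 5-chloro-4-(methoxymethoxy)-6-methyl-2-oxo-2H-pyran-3-carboxylate | COCOC1=C(C(=O)OC(C)(C)C)C(=O)OC(C)=C1Cl
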